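The indoxyl core carries its C3 carbonyl oxygen and N1 on neighbouring benzo carbons (C3a and C7a), the ortho pattern of a 2-nitroaryl alkyne, and C2 is a quaternary carbon bonded to N1 and two indol-3-yl groups. The route therefore rests on disconnecting N1–C2, the C3–O bond and one C2–C3' bond: a 2-nitrophenyl (N-Boc-indol-3-yl) alkyne undergoes internal redox cycloisomerisation to the 2-indolylisatogen, whose nitrone carbon is then attacked by indole in the same flask. One operation thus builds the five-membered ring, the ketone and the quaternary C2. The precursor is a Sonogashira-derived diaryl alkyne that keeps its Boc group; N–O reduction and Boc removal finish the synthesis.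

Key step: step 2

Remark on the chemistry: the Boc group of 2 is carried through the key step on purpose. A free-NH 3-alkynylindole is a labile, enamine-type donor alkyne that would bias oxygen delivery toward its own alkyne carbon and would give a less electrophilic nitrone. As a consequence C2 of 6 and 7 is stereogenic; both are expected as racemates, and the centre becomes achiral again in step 4.

Step 1
Reactants: 1 1-ethynyl-2-nitrobenzene; 2 tert-butyl 3-iodoindole-1-carboxylate
Product: 3 tert-butyl 3-[(2-nitrophenyl)ethynyl]indole-1-carboxylate
Conditions: PdCl2(PPh3)2 (2 mol %), CuI (4 mol %), Et3N, THF, rt, argon, slow addition of 1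
Reagents that add atoms: none
Why: Sonogashira coupling, in which the C3–I bond of the N-Boc-iodoindole adds to zerovalent palladium at room temperature and the copper acetylide of the acidic alkyne 1 transmetallates readily, while the nitro and Boc groups are inert.

Step 2
Reactants: 3 tert-butyl 3-[(2-nitrophenyl)ethynyl]indole-1-carboxylate; 4 indole
Product: 6 rac-tert-butyl 3-[1-hydroxy-2-(1H-indol-3-yl)-3-oxoindolin-2-yl]indole-1-carboxylate, via 2-(1-Boc-indol-3-yl)isatogen 5 (not isolated)
Conditions: PdCl2(MeCN)2 (5 mol %), MeCN, rt; then indole (1.2 equiv), InCl3 (20 mol %), rt
Reagents that add atoms: none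
Why: The divalent palladium π-acid activates the alkyne of 3 and a nitro oxygen attacks the alkyne carbon bound to the nitroarene in a 5-exo-dig closure, after which N–O scission leaves the C3 ketone, an ortho nitroso group and a metal carbenoid on the indolyl-bearing carbon. The nitroso nitrogen then captures that carbenoid carbon, which forms N1–C2 and closes the five-membered ring of the indoxyl (5-exo-trig with respect to the carbon–metal double bond) to give isatogen 5; this is the known cycloisomerisation of 2-nitrodiarylalkynes to 2-arylisatogens. InCl3 next coordinates the nitrone oxygen and indole 4 adds through C3 to the nitrone carbon in a Mannich-type aza-Friedel–Crafts step, the known Lewis-acid addition of indoles to isatogens, which forms C2–C3' and leaves the N-hydroxy group. The cascade needs oxygen delivery in the 5-exo rather than the 6-endo sense, which an aryl-type group on the distal alkyne carbon favours, and the Boc group keeps the indol-3-yl from acting as an enamine-type donor that would make its own alkyne carbon the electrophilic one. It also needs attack at the nitrone carbon and not at the ketone, secured by the iminium-like character of the coordinated nitrone next to the carbonyl, and indole is added only after 3 is consumed so that it cannot add to the activated alkyne. C2 of 6 is stereogenic only because one indole carries Boc; no element controls it, so 6 should form as the racemate and the centre disappears in step 4.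

Step 3
Reactants: 6 rac-tert-butyl 3-[1-hydroxy-2-(1H-indol-3-yl)-3-oxoindolin-2-yl]indole-1-carboxylate
Product: 7 rac-tert-butyl 3-[2-(1H-indol-3-yl)-3-oxoindolin-2-yl]indole-1-carboxylate
Conditions: Zn dust, AcOH, THF, rt
Reagents that add atoms: none
Why: Dissolving-metal reduction of an N,N-disubstituted hydroxylamine, in which zinc in acetic acid cleaves the N–O bond by electron transfer and protonation while the vinylogous-amide ketone, the indoles and the Boc carbamate should stay intact at room temperature and the racemic C2 centre is not touched.

Step 4
Reactants: 7 rac-tert-butyl 3-[2-(1H-indol-3-yl)-3-oxoindolin-2-yl]indole-1-carboxylate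
Product: 8 2,2-bis(3'-indolyl)indoxyl [2,2-di(1H-indol-3-yl)indolin-3-one]
Conditions: NaOMe (0.3 equiv), MeOH, THF, rt, argon
Reagents that add atoms: none
Why: Methanolysis of an N-Boc indole, in which catalytic methoxide transfers the Boc group to methanol because indolide is a good leaving group, while the quaternary C2 has no enolisable hydrogen; with both indolyl groups now identical, C2 is no longer a stereocentre.

Compound list
1 | 1-ethynyl-2-nitrobenzene | C#Cc1ccccc1[N+](=O)[O-] | starting material
2 | tert-butyl 3-iodoindole-1-carboxylate | CC(C)(C)OC(=O)n1cc(I)c2ccccc12 | starting material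
3 | tert-butyl 3-[(2-nitrophenyl)ethynyl]indole-1-carboxylate | CC(C)(C)OC(=O)n1cc(C#Cc2ccccc2[N+](=O)[O-])c2ccccc12 | intermediate
4 | indole (1H-indole) | c1ccc2[nH]ccc2c1 | starting material
5 | tert-butyl 3-(1-oxido-3-oxo-3H-indol-1-ium-2-yl)indole-1-carboxylate, the 2-(1-Boc-indol-3-yl)isatogen | CC(C)(C)OC(=O)n1cc(C2=[N+]([O-])c3ccccc3C2=O)c2ccccc12 | intermediate
6 | rac-tert-butyl 3-[1-hydroxy-2-(1H-indol-3-yl)-3-oxoindolin-2-yl]indole-1-carboxylate (racemic at C2) | CC(C)(C)OC(=O)n1cc(C2(c3c[nH]c4ccccc34)N(O)c3ccccc3C2=O)c2ccccc12 | intermediate
7 | rac-tert-butyl 3-[2-(1H-indol-3-yl)-3-oxoindolin-2-yl]indole-1-carboxylate (racemic at C2) | CC(C)(C)OC(=O)n1cc(C2(c3c[nH]c4ccccc34)Nc3ccccc3C2=O)c2ccccc12 | intermediate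
8 | 2,2-bis(3'-indolyl)indoxyl, 2,2-di(1H-indol-3-yl)indolin-3-one (achiral) | O=C1c2ccccc2NC1(c1c[nH]c2ccccc12)c1c[nH]c2ccccc12 | target

Total step count: 4
Longest linear sequence: 4 steps (2 → 3 → 6 → 7 → 8)

Steps most likely to fail

Step 2 (key step). What may go wrong:
- delivery of the nitro oxygen to the indolyl-bearing alkyne carbon (6-endo closure) instead of the arene-bound one;
- hydration or oligomerisation of the π-acid-activated alkyne;
- slow addition of indole to a nitrone carbon that is shielded by the Boc-indolyl group.

The fallback sets out from 3 and returns at 7. The nitro group of 3 is reduced chemoselectively with iron powder and NH4Cl in aqueous ethanol to tert-butyl 3-[(2-aminophenyl)ethynyl]indole-1-carboxylate F1. A 5-endo-dig hydroamination with catalytic NaAuCl4 in ethanol then closes the pyrrole ring to tert-butyl 3-(1H-indol-2-yl)indole-1-carboxylate F2. Oxygenation of the free-NH indole unit of F2 at C3 (O2 with catalytic CuCl, or an oxoammonium salt), followed by addition of indole 4 and a catalytic acid in the same flask, should give 7. This is the known oxidative dearomatisation and aza-Friedel–Crafts sequence of 2-arylindoles, and it runs through the cyclic ketimine that the next fallback isolates. The ring is closed here by hydroamination and the C3 oxygen comes from an external oxidant, so neither the regiochemistry of oxygen transfer nor an N–O reduction is at stake.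

Step 3. What may go wrong:
- acid-promoted ionisation at the aminal-type C2 with loss of an indolyl group;
- electron transfer into the ketone with scission of C2–N1;
- stalling of the reduction at the hindered N–OH.

The fallback sets out from isatogen 5, which is isolated by stopping step 2 before indole and InCl3 are added, and returns at 7. The nitrone is deoxygenated first with PPh3 in warm toluene to tert-butyl 3-(3-oxo-3H-indol-2-yl)indole-1-carboxylate F3. Indole 4 is then added to C2 of this cyclic C-acyl ketimine under catalysis by InCl3 or a Brønsted acid, the known aza-Friedel–Crafts reaction of 2-aryl-3H-indol-3-ones, which should give 7 directly. The oxygen is thus removed before the quaternary centre exists, and no reduction is needed afterwards.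

Step 1. What may go wrong:
- oxidative homocoupling (Glaser) of the acidic, electron-poor alkyne 1;
- base- or copper-induced decomposition of 1 outrunning the cross-coupling.

The fallback sets out from 2 and returns at 3, with the roles of the partners inverted. Sonogashira coupling of 2 with ethynyltrimethylsilane (C#C[Si](C)(C)C) should give tert-butyl 3-[(trimethylsilyl)ethynyl]indole-1-carboxylate F4. Desilylation with TBAF in THF at 0 °C gives tert-butyl 3-ethynylindole-1-carboxylate F5. A second Sonogashira coupling of F5 with 1-iodo-2-nitrobenzene (O=[N+]([O-])c1ccccc1I; PdCl2(PPh3)2, CuI, Et3N) then gives 3. The nitroarene is now the activated electrophile and the alkyne partner is the less acidic, electron-richer one.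

Further compounds
F1 | step 2 | tert-butyl 3-[(2-aminophenyl)ethynyl]indole-1-carboxylate | CC(C)(C)OC(=O)n1cc(C#Cc2ccccc2N)c2ccccc12
F2 | step 2 | tert-butyl 3-(1H-indol-2-yl)indole-1-carboxylate | CC(C)(C)OC(=O)n1cc(-c2cc3ccccc3[nH]2)c2ccccc12
F3 | step 3 | tert-butyl 3-(3-oxo-3H-indol-2-yl)indole-1-carboxylate | CC(C)(C)OC(=O)n1cc(C2=Nc3ccccc3C2=O)c2ccccc12
F4 | step 1 | tert-butyl 3-[(trimethylsilyl)ethynyl]indole-1-carboxylate | CC(C)(C)OC(=O)n1cc(C#C[Si](C)(C)C)c2ccccc12
F5 | step 1 | tert-butyl 3-ethynylindole-1-carboxylate | C#Cc1cn(C(=O)OC(C)(C)C)c2ccccc12
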